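Locants follow the C19 chain from the pentyl methyl (C1) to the vinyl end (C19). The oxolane ring is O–C6–C7–C8–C9. Everything rests on one feature: C5 on C6 and the oxygen on C7 stand cis on that ring, so a five-membered lactone (O7–C4–C5–C6–C7) can span them as a second, cis-fused ring. A palladium-catalysed carbonylative double cyclisation of an acyclic 7,9-syn diol forms O9–C6, C5–C4 and C4–O7 in one operation, closes both rings and sets C6. The precursor is a pent-4-ene-1,3-diol whose C10 and C11 oxygens are masked as a dioxolane. Later C4 takes up C1–C3, and the dioxolane becomes the epoxide that takes up C12–C19.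

Key step: step 6

Remark: the target is read as (6S,7S,9R,10R), with C5/O7 cis and C5/C10 trans on the oxolane, and with O7/O9 and O9/O10 both syn; aldehyde 1 is assumed to be used as freshly distilled monomer, because it oligomerises and can epimerise on storage.

Step 1
Reactants: 1 (R)-2,2-dimethyl-1,3-dioxolane-4-carbaldehyde ((R)-glyceraldehyde acetonide; its stereocentre becomes C10)
Product: 3 (1R)-1-[(4R)-2,2-dimethyl-1,3-dioxolan-4-yl]but-3-en-1-ol (9,10-syn), via diisopinocampheylborinate ester 2 (not isolated)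
Conditions: (+)-Ipc2BOMe [(−)-α-pinene series], allylMgBr, Et2O, 0 °C to rt; 1, −78 °C; then NaOH, H2O2, 0 °C to rt
Reagents that add atoms: allylmagnesium bromide, C=CC[Mg]Br
Why: Brown asymmetric allylboration through a closed Zimmerman–Traxler chair, in which the (−)-α-pinene-derived ligands send allyl to the Re face of the aldehyde and override the Felkin–Anh (9,10-anti) bias of 1, so that C9 is set as R while C10 is carried over from 1; oxidative work-up cleaves 2, and any anti epimer is removed by chromatography.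

Step 2
Reactants: 3 (1R)-1-[(4R)-2,2-dimethyl-1,3-dioxolan-4-yl]but-3-en-1-ol
Product: 4 tert-butyl (1R)-1-[(4R)-2,2-dimethyl-1,3-dioxolan-4-yl]but-3-en-1-yl carbonate
Conditions: Boc2O, DMAP (cat.), MeCN, rt
Reagents that add atoms: di-tert-butyl dicarbonate, CC(C)(C)OC(=O)OC(=O)OC(C)(C)C
Why: DMAP-catalysed O-acylation (carbonate formation) of the only hydroxyl group installs the internal oxygen nucleophile for the next step without touching a stereocentre.

Step 3
Reactants: 4 tert-butyl (1R)-1-[(4R)-2,2-dimethyl-1,3-dioxolan-4-yl]but-3-en-1-yl carbonate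
Product: 5 (4R,6S)-4-[(4R)-2,2-dimethyl-1,3-dioxolan-4-yl]-6-(iodomethyl)-1,3-dioxan-2-one (4,6-cis)
Conditions: IBr, toluene, −85 °C; aq Na2S2O3/NaHCO3
Reagents that add atoms: iodine monobromide, IBr
Why: Iodocarbonate cyclisation (electrophilic 6-exo halocyclisation of a homoallylic tert-butyl carbonate), in which the carbonyl oxygen opens the iodonium ion at C7 through a chair with the dioxolanyl and iodomethyl groups both equatorial, which sets C7 as S (7,9-syn), while bromide takes up the tert-butyl cation.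

Step 4
Reactants: 5 (4R,6S)-4-[(4R)-2,2-dimethyl-1,3-dioxolan-4-yl]-6-(iodomethyl)-1,3-dioxan-2-one
Product: 7 (1R)-1-[(4R)-2,2-dimethyl-1,3-dioxolan-4-yl]-2-[(2S)-oxiran-2-yl]ethan-1-ol, via iododiol 6 (not isolated)
Conditions: K2CO3, MeOH, rt
Reagents that add atoms: none
Why: Carbonate methanolysis followed by intramolecular Williamson closure (3-exo-tet) of O7 onto C6, which is much faster than 5-exo-tet attack by O9; no C–O bond at C7 or C9 is broken, so both configurations are kept.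

Step 5
Reactants: 7 (1R)-1-[(4R)-2,2-dimethyl-1,3-dioxolan-4-yl]-2-[(2S)-oxiran-2-yl]ethan-1-ol
Product: 9 (1R,3S)-1-[(4R)-2,2-dimethyl-1,3-dioxolan-4-yl]pent-4-ene-1,3-diol (7,9-syn), via sulfonium betaine 8 (not isolated)
Conditions: Me3SI (excess), n-BuLi, THF, −10 °C to rt
Reagents that add atoms: trimethylsulfonium iodide, C[S+](C)C.[I-]
Why: Methylenative opening of a terminal epoxide by excess dimethylsulfonium methylide (one-carbon homologation to an allylic alcohol), in which SN2 attack at unhindered C6 gives 8 and further ylide induces β-elimination of dimethyl sulfide to the C5=C6 alkene; the C7–O bond stays intact, and the lithium alkoxide at O9 is a spectator because its 4-exo and 5-endo closures are disfavoured.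

Step 6
Reactants: 9 (1R,3S)-1-[(4R)-2,2-dimethyl-1,3-dioxolan-4-yl]pent-4-ene-1,3-diol
Product: 12 (3aS,5R,6aS)-5-[(4R)-2,2-dimethyl-1,3-dioxolan-4-yl]tetrahydrofuro[3,2-b]furan-2(3H)-one (cis-fused; dioxolanyl on the convex face), via alkylpalladium chloride 10 (not isolated), via acylpalladium chloride 11 (not isolated)
Conditions: PdCl2 (10 mol %), CuCl2 (anhydrous, 3 equiv), NaOAc (3 equiv), CO (1 atm), AcOH, rt
Reagents that add atoms: carbon monoxide, [C-]#[O+]
Why: Coordination of the C5=C6 alkene to divalent palladium makes C6 electrophilic, O9 attacks it from the face opposite the metal to give 10, CO inserts into the C5–Pd bond to give 11, O7 displaces palladium from C4, and CuCl2 returns the released zerovalent palladium to the divalent state. The reaction type is the known Wacker-type oxypalladation–carbonylation–lactonisation of pent-4-ene-1,3-diols to 2,6-dioxabicyclo[3.3.0]octan-3-ones, applied here to a new diol. The oxolane closes 5-exo-trig at the alkene and the lactone closes 5-exo-trig at the acyl carbon. C6, the only new stereocentre, is controlled by C7: oxypalladation is reversible and only the epimer with C5 cis to O7 can lactonise, since a trans-fused bicyclo[3.3.0] lactone is too strained, so C6 emerges S, and because O7 and O9 are syn in 9, C10 then sits on the convex face, trans to C5 across the ring oxygen. The step needs alkene-face selectivity, regioselectivity and a choice among four oxygens: the terminal alkene favours 5-exo over 6-endo attack, allylic O7 could only form a three- or four-membered ring, and O10 and O11 are locked in the dioxolane, which leaves O9 as the only nucleophile. NaOAc buffers the HCl formed so that the dioxolane is neither hydrolysed nor shifted onto O9.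

Step 7
Reactants: 12 (3aS,5R,6aS)-5-[(4R)-2,2-dimethyl-1,3-dioxolan-4-yl]tetrahydrofuro[3,2-b]furan-2(3H)-one
Product: 13 (3aS,5R,6aS)-5-[(4R)-2,2-dimethyl-1,3-dioxolan-4-yl]hexahydrofuro[3,2-b]furan-2-ol (lactol, both anomers at C4)
Conditions: i-Bu2AlH, CH2Cl2, −78 °C; aq potassium sodium tartrate
Reagents that add atoms: none
Why: Partial reduction of a γ-lactone, whose tetrahedral aluminium hemiacetal persists at −78 °C and gives the lactol only on work-up, with the ketal inert.

Step 8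
Reactants: 13 (3aS,5R,6aS)-5-[(4R)-2,2-dimethyl-1,3-dioxolan-4-yl]hexahydrofuro[3,2-b]furan-2-ol
Product: 15 (2S,3S,5R)-5-[(4R)-2,2-dimethyl-1,3-dioxolan-4-yl]-2-[(2Z)-pent-2-en-1-yl]oxolan-3-ol, via open hydroxy aldehyde 14 (not isolated)
Conditions: n-PrPPh3Br (excess), NaN(SiMe3)2, THF, 0 °C; then 13, −78 °C to rt
Reagents that add atoms: propyltriphenylphosphonium bromide, CCC[P+](c1ccccc1)(c1ccccc1)c1ccccc1.[Br-]
Why: Wittig olefination of a lactol through its open tautomer 14 with excess non-stabilised ylide (one equivalent is spent on the hydroxyl proton), fast enough at low temperature to outrun β-elimination of the ring oxygen; the alkene geometry is irrelevant because it is saturated next, and O7 is released as the free alcohol.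

Step 9
Reactants: 15 (2S,3S,5R)-5-[(4R)-2,2-dimethyl-1,3-dioxolan-4-yl]-2-[(2Z)-pent-2-en-1-yl]oxolan-3-ol
Product: 16 (2S,3S,5R)-5-[(4R)-2,2-dimethyl-1,3-dioxolan-4-yl]-2-pentyloxolan-3-ol
Conditions: H2 (1 atm), Pd/C (10 wt %), EtOAc, rt
Reagents that add atoms: none
Why: Heterogeneous catalytic hydrogenation of the only C=C bond under neutral conditions that leave the ketal, the ring ether and all stereocentres untouched.

Step 10
Reactants: 16 (2S,3S,5R)-5-[(4R)-2,2-dimethyl-1,3-dioxolan-4-yl]-2-pentyloxolan-3-ol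
Product: 17 tert-butyl{[(2S,3S,5R)-5-[(4R)-2,2-dimethyl-1,3-dioxolan-4-yl]-2-pentyloxolan-3-yl]oxy}dimethylsilane
Conditions: TBSOTf, 2,6-lutidine, CH2Cl2, −78 to 0 °C
Reagents that add atoms: tert-butyldimethylsilyl triflate, CC(C)(C)[Si](C)(C)OS(=O)(=O)C(F)(F)F
Why: Silyl ether formation with the triflate, which is reactive enough for a secondary alcohol flanked by the cis pentyl chain, marks O7 so that only O10 can be acylated later.

Step 11
Reactants: 17 tert-butyl{[(2S,3S,5R)-5-[(4R)-2,2-dimethyl-1,3-dioxolan-4-yl]-2-pentyloxolan-3-yl]oxy}dimethylsilane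
Product: 18 (1R)-1-[(2R,4S,5S)-4-(tert-butyldimethylsilyloxy)-5-pentyloxolan-2-yl]ethane-1,2-diol
Conditions: AcOH/H2O (4:1), rt
Reagents that add atoms: none
Why: Acid-catalysed ketal hydrolysis, in which the terminal dioxolane ionises to a tertiary oxocarbenium ion far faster than the hindered secondary silyl ether is solvolysed.

Step 12
Reactants: 18 (1R)-1-[(2R,4S,5S)-4-(tert-butyldimethylsilyloxy)-5-pentyloxolan-2-yl]ethane-1,2-diol
Product: 20 tert-butyl(dimethyl){[(2S,3S,5R)-5-[(2R)-oxiran-2-yl]-2-pentyloxolan-3-yl]oxy}silane, via primary tosylate 19 (not isolated)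
Conditions: TsCl, Et3N, Bu2SnO (5 mol %), CH2Cl2, 0 °C to rt; then K2CO3, MeOH, rt
Reagents that add atoms: none
Why: Stannylene-acetal-catalysed regioselective sulfonylation of the primary hydroxyl followed by Williamson epoxide closure, in which O10 is the nucleophile and its bond to C10 is never broken, so C10 stays R.

Step 13
Reactants: 20 tert-butyl(dimethyl){[(2S,3S,5R)-5-[(2R)-oxiran-2-yl]-2-pentyloxolan-3-yl]oxy}silane; 21 8-bromooct-1-ene
Product: 23 (1R)-1-[(2R,4S,5S)-4-(tert-butyldimethylsilyloxy)-5-pentyloxolan-2-yl]dec-9-en-1-ol, via oct-7-enylmagnesium bromide 22 (not isolated)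
Conditions: 21, Mg, THF, rt to 40 °C; CuI (10 mol %), −30 °C; then 20, −30 to 0 °C; aq NH4Cl
Reagents that add atoms: none
Why: Copper-catalysed Grignard opening of a terminal epoxide by SN2 attack at unsubstituted C11 forms C11–C12 and frees O10 as the only hydroxyl group, with C10 untouched.

Step 14
Reactants: 23 (1R)-1-[(2R,4S,5S)-4-(tert-butyldimethylsilyloxy)-5-pentyloxolan-2-yl]dec-9-en-1-ol; 24 hexadecanoyl (palmitoyl) chloride
Product: 25 (1R)-1-[(2R,4S,5S)-4-(tert-butyldimethylsilyloxy)-5-pentyloxolan-2-yl]dec-9-en-1-yl hexadecanoate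
Conditions: 24, Et3N, DMAP (cat.), CH2Cl2, 0 °C to rt
Reagents that add atoms: none
Why: DMAP-catalysed esterification with an acid chloride (nucleophilic catalysis) at the only free hydroxyl group, with retention at C10.

Step 15
Reactants: 25 (1R)-1-[(2R,4S,5S)-4-(tert-butyldimethylsilyloxy)-5-pentyloxolan-2-yl]dec-9-en-1-yl hexadecanoate
Product: 26 (1R)-1-[(2R,4S,5S)-4-hydroxy-5-pentyloxolan-2-yl]dec-9-en-1-yl hexadecanoate, the target (6S,7S,9R,10R)
Conditions: HF·pyridine, pyridine, THF, 0 °C to rt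
Reagents that add atoms: none
Why: Fluoride-induced desilylation driven by the Si–F bond under mildly acidic conditions that spare the ester and the terminal alkene and give no base-promoted acyl shift, which is also disfavoured because O7 and C10 lie on opposite ring faces.

Compound list
1 | (R)-2,2-dimethyl-1,3-dioxolane-4-carbaldehyde | CC1(C)OC[C@@H](O1)C=O | starting material
2 | (1R)-1-[(4R)-2,2-dimethyl-1,3-dioxolan-4-yl]but-3-en-1-yl diisopinocampheylborinate, (−)-α-pinene series | CC1(C)OC[C@@H](O1)[C@H](OB([C@@H]2[C@@H](C)[C@@H]3C[C@H](C2)C3(C)C)[C@@H]2[C@@H](C)[C@@H]3C[C@H](C2)C3(C)C)CC=C | intermediate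
3 | (1R)-1-[(4R)-2,2-dimethyl-1,3-dioxolan-4-yl]but-3-en-1-ol | CC1(C)OC[C@@H](O1)[C@H](O)CC=C | intermediate
4 | tert-butyl (1R)-1-[(4R)-2,2-dimethyl-1,3-dioxolan-4-yl]but-3-en-1-yl carbonate | CC1(C)OC[C@@H](O1)[C@H](OC(=O)OC(C)(C)C)CC=C | intermediate
5 | (4R,6S)-4-[(4R)-2,2-dimethyl-1,3-dioxolan-4-yl]-6-(iodomethyl)-1,3-dioxan-2-one | CC1(C)OC[C@@H](O1)[C@H]2C[C@@H](CI)OC(=O)O2 | intermediate
6 | (2S,4R)-4-[(4R)-2,2-dimethyl-1,3-dioxolan-4-yl]-1-iodobutane-2,4-diol | CC1(C)OC[C@@H](O1)[C@H](O)C[C@H](O)CI | intermediate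
7 | (1R)-1-[(4R)-2,2-dimethyl-1,3-dioxolan-4-yl]-2-[(2S)-oxiran-2-yl]ethan-1-ol | CC1(C)OC[C@@H](O1)[C@H](O)C[C@H]2CO2 | intermediate
8 | [(3S,5R)-5-[(4R)-2,2-dimethyl-1,3-dioxolan-4-yl]-5-hydroxy-3-oxidopentyl]dimethylsulfonium (betaine) | CC1(C)OC[C@@H](O1)[C@H](O)C[C@H]([O-])CC[S+](C)C | intermediate
9 | (1R,3S)-1-[(4R)-2,2-dimethyl-1,3-dioxolan-4-yl]pent-4-ene-1,3-diol | CC1(C)OC[C@@H](O1)[C@H](O)C[C@H](O)C=C | intermediate
10 | alkylpalladium chloride from oxypalladation (oxolane closed, C5–Pd, O7 free and cis to C5; further ligands on palladium omitted) | CC1(C)OC[C@@H](O1)[C@H]2C[C@H](O)[C@H](C[Pd]Cl)O2 | intermediate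
11 | acylpalladium chloride after CO insertion (C5–C4(=O)–Pd; further ligands on palladium omitted) | CC1(C)OC[C@@H](O1)[C@H]2C[C@H](O)[C@H](CC(=O)[Pd]Cl)O2 | intermediate
12 | (3aS,5R,6aS)-5-[(4R)-2,2-dimethyl-1,3-dioxolan-4-yl]tetrahydrofuro[3,2-b]furan-2(3H)-one | CC1(C)OC[C@@H](O1)[C@H]2C[C@@H]3OC(=O)C[C@@H]3O2 | intermediate
13 | (3aS,5R,6aS)-5-[(4R)-2,2-dimethyl-1,3-dioxolan-4-yl]hexahydrofuro[3,2-b]furan-2-ol (both anomers) | CC1(C)OC[C@@H](O1)[C@H]2C[C@@H]3OC(O)C[C@@H]3O2 | intermediate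
14 | 2-[(2S,3S,5R)-5-[(4R)-2,2-dimethyl-1,3-dioxolan-4-yl]-3-hydroxyoxolan-2-yl]acetaldehyde | CC1(C)OC[C@@H](O1)[C@H]2C[C@H](O)[C@H](CC=O)O2 | intermediate
15 | (2S,3S,5R)-5-[(4R)-2,2-dimethyl-1,3-dioxolan-4-yl]-2-[(2Z)-pent-2-en-1-yl]oxolan-3-ol | CC1(C)OC[C@@H](O1)[C@H]2C[C@H](O)[C@H](C/C=C\CC)O2 | intermediate
16 | (2S,3S,5R)-5-[(4R)-2,2-dimethyl-1,3-dioxolan-4-yl]-2-pentyloxolan-3-ol | CC1(C)OC[C@@H](O1)[C@H]2C[C@H](O)[C@H](CCCCC)O2 | intermediate
17 | tert-butyl{[(2S,3S,5R)-5-[(4R)-2,2-dimethyl-1,3-dioxolan-4-yl]-2-pentyloxolan-3-yl]oxy}dimethylsilane | CC1(C)OC[C@@H](O1)[C@H]2C[C@H](O[Si](C)(C)C(C)(C)C)[C@H](CCCCC)O2 | intermediate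
18 | (1R)-1-[(2R,4S,5S)-4-(tert-butyldimethylsilyloxy)-5-pentyloxolan-2-yl]ethane-1,2-diol | OC[C@@H](O)[C@H]1C[C@H](O[Si](C)(C)C(C)(C)C)[C@H](CCCCC)O1 | intermediate
19 | (2R)-2-[(2R,4S,5S)-4-(tert-butyldimethylsilyloxy)-5-pentyloxolan-2-yl]-2-hydroxyethyl 4-methylbenzenesulfonate | Cc1ccc(cc1)S(=O)(=O)OC[C@@H](O)[C@H]2C[C@H](O[Si](C)(C)C(C)(C)C)[C@H](CCCCC)O2 | intermediate
20 | tert-butyl(dimethyl){[(2S,3S,5R)-5-[(2R)-oxiran-2-yl]-2-pentyloxolan-3-yl]oxy}silane | C1O[C@H]1[C@H]2C[C@H](O[Si](C)(C)C(C)(C)C)[C@H](CCCCC)O2 | intermediate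
21 | 8-bromooct-1-ene | C=CCCCCCCBr | starting material
22 | oct-7-enylmagnesium bromide | C=CCCCCCC[Mg]Br | intermediate
23 | (1R)-1-[(2R,4S,5S)-4-(tert-butyldimethylsilyloxy)-5-pentyloxolan-2-yl]dec-9-en-1-ol | C=CCCCCCCC[C@@H](O)[C@H]1C[C@H](O[Si](C)(C)C(C)(C)C)[C@H](CCCCC)O1 | intermediate
24 | hexadecanoyl (palmitoyl) chloride | CCCCCCCCCCCCCCCC(=O)Cl | starting material
25 | (1R)-1-[(2R,4S,5S)-4-(tert-butyldimethylsilyloxy)-5-pentyloxolan-2-yl]dec-9-en-1-yl hexadecanoate | C=CCCCCCCC[C@@H](OC(=O)CCCCCCCCCCCCCCC)[C@H]1C[C@H](O[Si](C)(C)C(C)(C)C)[C@H](CCCCC)O1 | intermediate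
26 | (1R)-1-[(2R,4S,5S)-4-hydroxy-5-pentyloxolan-2-yl]dec-9-en-1-yl hexadecanoate | C=CCCCCCCC[C@@H](OC(=O)CCCCCCCCCCCCCCC)[C@H]1C[C@H](O)[C@H](CCCCC)O1 | target

Total step count: 15
Longest linear sequence: 15 steps (1 to 26); 21 and 24 enter as purchased materials.

Steps most likely to fail

1. Step 6.
- What may go wrong: the Lewis-acidic CuCl2/AcOH medium may strip the dioxolane or shift it onto O9. Zerovalent palladium may deposit before it is reoxidised. The alkylpalladium stage may be drained by β-hydride elimination or chloride capture before CO inserts.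
- Fallback, from 9 back to 12, without palladium or CO: cross-metathesis of 9 with methyl acrylate (second-generation Grubbs catalyst, CH2Cl2, 40 °C) should give methyl (2E,4S,6R)-6-[(4R)-2,2-dimethyl-1,3-dioxolan-4-yl]-4,6-dihydroxyhex-2-enoate F1. Catalytic DBU in toluene then starts a reversible 5-exo oxa-Michael addition of O9 to C6. Only the adduct with C5 cis to O7 can lactonise, and this drains the equilibrium to 12.

2. Step 3.
- What may go wrong: the dioxolane oxygen on C10 may compete with the carbonate carbonyl for the iodonium ion (5-exo ether formation with breakdown of the ketal). The chair preference that sets C7 may also erode, which lowers facial selectivity.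
- Fallback, from 3 back to 9, setting C7 by chelate-controlled hydride delivery instead of halocyclisation:
  - Silylation (TBSCl, imidazole, DMF) gives tert-butyl{[(1R)-1-[(4R)-2,2-dimethyl-1,3-dioxolan-4-yl]but-3-en-1-yl]oxy}dimethylsilane F2.
  - Ozonolysis (O3, CH2Cl2, −78 °C; PPh3) gives (3R)-3-(tert-butyldimethylsilyloxy)-3-[(4R)-2,2-dimethyl-1,3-dioxolan-4-yl]propanal F3.
  - Vinylmagnesium bromide (THF, −78 °C) gives (5R)-5-(tert-butyldimethylsilyloxy)-5-[(4R)-2,2-dimethyl-1,3-dioxolan-4-yl]pent-1-en-3-ol F4 as both C7 epimers.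
  - Dess–Martin periodinane converges them to (5R)-5-(tert-butyldimethylsilyloxy)-5-[(4R)-2,2-dimethyl-1,3-dioxolan-4-yl]pent-1-en-3-one F5.
  - Pyridine-buffered HF·pyridine in THF frees (5R)-5-[(4R)-2,2-dimethyl-1,3-dioxolan-4-yl]-5-hydroxypent-1-en-3-one F6.
  - Narasaka–Prasad reduction (Et2BOMe, NaBH4, THF/MeOH, −78 °C) delivers hydride to the boron chelate to give the 7,9-syn diol 9.

3. Step 8.
- What may go wrong: the base may deprotonate C5 of the open form and expel the ring oxygen (retro-oxa-Michael), with reclosure scrambling C6. The lactol may also open too slowly for clean olefination.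
- Fallback, from 12 back to 17, with no aldehyde stage:
  - LiAlH4 (THF, 0 °C) reduces 12 to (2S,3S,5R)-5-[(4R)-2,2-dimethyl-1,3-dioxolan-4-yl]-2-(2-hydroxyethyl)oxolan-3-ol F7.
  - TsCl in pyridine at 0 °C sulfonylates the primary hydroxyl to give 2-[(2S,3S,5R)-5-[(4R)-2,2-dimethyl-1,3-dioxolan-4-yl]-3-hydroxyoxolan-2-yl]ethyl 4-methylbenzenesulfonate F8.
  - Immediate silylation (TBSOTf, 2,6-lutidine) gives 2-[(2S,3S,5R)-3-(tert-butyldimethylsilyloxy)-5-[(4R)-2,2-dimethyl-1,3-dioxolan-4-yl]oxolan-2-yl]ethyl 4-methylbenzenesulfonate F9.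
  - Copper-catalysed Grignard–tosylate coupling (n-PrMgCl, Li2CuCl4 cat., THF, −20 to 0 °C) forms C4–C3 and gives 17 directly.

Further compounds
F1 | step 6 | methyl (2E,4S,6R)-6-[(4R)-2,2-dimethyl-1,3-dioxolan-4-yl]-4,6-dihydroxyhex-2-enoate | CC1(C)OC[C@@H](O1)[C@H](O)C[C@H](O)/C=C/C(=O)OC
F2 | step 3 | tert-butyl{[(1R)-1-[(4R)-2,2-dimethyl-1,3-dioxolan-4-yl]but-3-en-1-yl]oxy}dimethylsilane | CC1(C)OC[C@@H](O1)[C@H](O[Si](C)(C)C(C)(C)C)CC=C
F3 | step 3 | (3R)-3-(tert-butyldimethylsilyloxy)-3-[(4R)-2,2-dimethyl-1,3-dioxolan-4-yl]propanal | CC1(C)OC[C@@H](O1)[C@H](O[Si](C)(C)C(C)(C)C)CC=O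
F4 | step 3 | (5R)-5-(tert-butyldimethylsilyloxy)-5-[(4R)-2,2-dimethyl-1,3-dioxolan-4-yl]pent-1-en-3-ol (both C3 epimers) | CC1(C)OC[C@@H](O1)[C@H](O[Si](C)(C)C(C)(C)C)CC(O)C=C
F5 | step 3 | (5R)-5-(tert-butyldimethylsilyloxy)-5-[(4R)-2,2-dimethyl-1,3-dioxolan-4-yl]pent-1-en-3-one | CC1(C)OC[C@@H](O1)[C@H](O[Si](C)(C)C(C)(C)C)CC(=O)C=C
F6 | step 3 | (5R)-5-[(4R)-2,2-dimethyl-1,3-dioxolan-4-yl]-5-hydroxypent-1-en-3-one | CC1(C)OC[C@@H](O1)[C@H](O)CC(=O)C=C
F7 | step 8 | (2S,3S,5R)-5-[(4R)-2,2-dimethyl-1,3-dioxolan-4-yl]-2-(2-hydroxyethyl)oxolan-3-ol | CC1(C)OC[C@@H](O1)[C@H]2C[C@H](O)[C@H](CCO)O2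
F8 | step 8 | 2-[(2S,3S,5R)-5-[(4R)-2,2-dimethyl-1,3-dioxolan-4-yl]-3-hydroxyoxolan-2-yl]ethyl 4-methylbenzenesulfonate | CC1(C)OC[C@@H](O1)[C@H]2C[C@H](O)[C@H](CCOS(=O)(=O)c3ccc(C)cc3)O2
F9 | step 8 | 2-[(2S,3S,5R)-3-(tert-butyldimethylsilyloxy)-5-[(4R)-2,2-dimethyl-1,3-dioxolan-4-yl]oxolan-2-yl]ethyl 4-methylbenzenesulfonate | CC1(C)OC[C@@H](O1)[C@H]2C[C@H](O[Si](C)(C)C(C)(C)C)[C@H](CCOS(=O)(=O)c3ccc(C)cc3)O2
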